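**Retrosynthetic overview**
1. No ring is built: rings A, C and B of the flavanone half are bought as (2S)-naringenin 1, which supplies the only stereocentre (C2). Its 7- and 4'-OH are benzylated to give 2, so the chelated 5-OH is the only free phenol.
2. Rings A, C and B of the flavone half are bought as apigenin 3, which is perbenzylated to 4.
3. Key disconnection: the C6–C8 biaryl bond between two natively nucleophilic phloroglucinol-type carbons. C8 of flavone 4 is inverted in polarity to an aryl cation equivalent, aryllead triacetate 5, which arylates C6 of 2 ortho to its 5-OH and gives 6.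
4. Global hydrogenolysis of the five benzyl ethers of 6 gives target 7.

Assumption: the SMILES defines only C2 (S) and no axial descriptor, so the hindered C6–C8 biaryl axis is left uncontrolled, and (2S)-naringenin of ≥98% ee is taken as a commercial material (ee checked by chiral HPLC after steps 1, 3 and 4).

**Step 1**
Reactants: 1 (2S)-naringenin
Product: 2 (2S)-7,4'-di-O-benzylnaringenin
Conditions: BnOH (2.2 equiv), PPh3 (2.3 equiv), DIAD (2.3 equiv), THF, 0 °C → rt
Reagents that add atoms: benzyl alcohol, OCc1ccccc1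
Why: Mitsunobu etherification alkylates only the two acidic, unchelated phenols (7-OH, 4'-OH) while the hydrogen-bonded 5-OH stays free, and without carbonate or hydroxide base there is no retro-oxa-Michael opening of ring C, so C2 (S) is retained.

**Step 2**
Reactants: 3 apigenin
Product: 4 5,7,4'-tri-O-benzylapigenin
Conditions: BnBr (4 equiv), K2CO3 (5 equiv), Bu4NI (cat.), DMF, 80 °C
Reagents that add atoms: benzyl bromide, BrCc1ccccc1
Why: Williamson ether synthesis under forcing conditions also alkylates the chelated 5-OH; the flavone has no stereocentre and no base-sensitive group.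

**Step 3**
Reactants: 4 5,7,4'-tri-O-benzylapigenin; 2 (2S)-7,4'-di-O-benzylnaringenin
Product: 6 (2S)-7,4'-di-O-benzyl-6-(5,7,4'-tri-O-benzylapigenin-8-yl)naringenin, via flavon-8-yllead triacetate 5 (not isolated)
Conditions: 4 (1.3 equiv), Pb(OAc)4 (1.2 equiv), Hg(OCOCF3)2 (10 mol%), CHCl3, 40 °C; then 2 (1.0 equiv), pyridine (4 equiv), 60 °C
Reagents that add atoms: none
Why: Proposed new method: Hg(OCOCF3)2 mercurates the least hindered, triply oxygen-activated C8–H of 4 (the position at which fully O-alkylated 5,7-dioxygenated flavones are halogenated), mercury-to-lead exchange with Pb(OAc)4 turns this natively nucleophilic carbon into the aryl cation equivalent 5, the 5-OH of 2 then replaces an acetate on tetravalent lead and reductive ligand coupling delivers the aryl group to the only free ortho carbon (C6) before tautomerisation restores the phenol; the closest known reactions are the direct plumbation of polyalkoxyarenes, the mercury-catalysed tin-to-lead exchange and the Pinhey arylation of hindered phenols by aryllead triacetates, no carbon stereocentre is formed or touched (pyridine is too weak a base to open ring C, and Pb(OAc)4 is kept limiting to 4 so no free oxidant meets the flavanone), and the new axis is uncontrolled.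

**Step 4**
Reactants: 6 (2S)-7,4'-di-O-benzyl-6-(5,7,4'-tri-O-benzylapigenin-8-yl)naringenin
Product: 7 (2S)-6-[5,7-dihydroxy-2-(4-hydroxyphenyl)-4-oxo-4H-chromen-8-yl]-5,7-dihydroxy-2-(4-hydroxyphenyl)chroman-4-one
Conditions: H2 (1 atm), Pd/C (10 wt% Pd on carbon), THF–MeOH 1:1, rt; stopped at full debenzylation
Reagents that add atoms: none
Why: Catalytic hydrogenolysis cleaves the five aryl benzyl ethers under neutral conditions, so C2 (S) cannot epimerise by acid- or base-mediated ring opening, and the chelated ketone, the flavone C2=C3 bond and the ring C ether react much more slowly at 1 atm.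

**Compound list**
1 | (2S)-naringenin, (2S)-5,7-dihydroxy-2-(4-hydroxyphenyl)chroman-4-one | O=C1C[C@@H](c2ccc(O)cc2)Oc2cc(O)cc(O)c21 | starting material
2 | (2S)-7-(benzyloxy)-2-[4-(benzyloxy)phenyl]-5-hydroxychroman-4-one | O=C1C[C@@H](c2ccc(OCc3ccccc3)cc2)Oc2cc(OCc3ccccc3)cc(O)c21 | intermediate
3 | apigenin, 5,7-dihydroxy-2-(4-hydroxyphenyl)-4H-chromen-4-one | O=c1cc(-c2ccc(O)cc2)oc2cc(O)cc(O)c12 | starting material
4 | 5,7-bis(benzyloxy)-2-[4-(benzyloxy)phenyl]-4H-chromen-4-one | O=c1cc(-c2ccc(OCc3ccccc3)cc2)oc2cc(OCc3ccccc3)cc(OCc3ccccc3)c12 | intermediate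
5 | {5,7-bis(benzyloxy)-2-[4-(benzyloxy)phenyl]-4-oxo-4H-chromen-8-yl}lead triacetate | CC(=O)O[Pb](OC(C)=O)(OC(C)=O)c1c(OCc2ccccc2)cc(OCc2ccccc2)c2c(=O)cc(-c3ccc(OCc4ccccc4)cc3)oc12 | intermediate
6 | (2S)-7-(benzyloxy)-2-[4-(benzyloxy)phenyl]-6-{5,7-bis(benzyloxy)-2-[4-(benzyloxy)phenyl]-4-oxo-4H-chromen-8-yl}-5-hydroxychroman-4-one (axis undefined) | O=C1C[C@@H](c2ccc(OCc3ccccc3)cc2)Oc2cc(OCc3ccccc3)c(-c3c(OCc4ccccc4)cc(OCc4ccccc4)c4c(=O)cc(-c5ccc(OCc6ccccc6)cc5)oc34)c(O)c21 | intermediate
7 | (2S)-6-[5,7-dihydroxy-2-(4-hydroxyphenyl)-4-oxo-4H-chromen-8-yl]-5,7-dihydroxy-2-(4-hydroxyphenyl)chroman-4-one (axis undefined) | O=C1C[C@@H](c2ccc(O)cc2)Oc2cc(O)c(-c3c(O)cc(O)c4c(=O)cc(-c5ccc(O)cc5)oc34)c(O)c21 | target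

**Totals**
Total step count: 4. Longest linear sequence: 3 steps (1 → 2 → 6 → 7, or 3 → 4 → 6 → 7).

**Steps most likely to fail**

Step 3 (site and rate of the C–H plumbation; hindered tetra-ortho-substituted biaryl). The fallback sets out from 4 and comes back at 5. Iodination of 4 with N-iodosuccinimide (cat. CF3CO2H, MeCN, rt) at C8 gives 8-iodo-5,7,4'-tri-O-benzylapigenin F1. Stannylation with Me3SnSnMe3 and Pd(PPh3)4 (toluene, 100 °C) gives 8-(trimethylstannyl)-5,7,4'-tri-O-benzylapigenin F2. Tin-to-lead exchange with Pb(OAc)4 and Hg(OAc)2 (cat.) in CHCl3 at 40 °C then gives regiochemically defined 5, to which 2 and pyridine are added as in step 3. This removes the uncertain C–H metalation and leaves only the ligand coupling to be optimised.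

Step 4 (over-reduction of the flavone C2=C3 bond or of ring C, or incomplete five-fold debenzylation). The fallback sets out from 1 and 3 and comes back at 7, replacing benzyl by acetal protection so that no reducing agent is needed. Compound 1 with MOMCl and iPr2NEt (CH2Cl2, 0 °C) gives (2S)-7,4'-di-O-(methoxymethyl)naringenin F3. Compound 3 with NaH and MOMCl (DMF, 0 °C → rt) gives 5,7,4'-tri-O-(methoxymethyl)apigenin F4. Plumbation of F4 under the step 3 conditions gives, in the flask, the 8-lead triacetate of tri-O-(methoxymethyl)apigenin F5, which arylates F3 to (2S)-7,4'-di-O-(methoxymethyl)-6-[5,7,4'-tri-O-(methoxymethyl)apigenin-8-yl]naringenin F6. Treatment with 3 M HCl in MeOH at 50 °C removes the five acetals and gives 7.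

Step 1 (mixtures of mono- and di-ether, or erosion of ee from the batch of 1 or during alkylation). The fallback sets out from 1 and comes back at 2, establishing optical purity by resolution instead of relying on retention. Compound 1 is benzylated conventionally (BnBr 2.1 equiv, K2CO3, acetone, reflux), accepting ring opening and reclosure, to give racemic 7,4'-di-O-benzylnaringenin F7. Preparative chiral SFC on an amylose tris(3,5-dimethylphenylcarbamate) phase then gives the (2S)-enantiomer, which is 2. The (2R)-enantiomer is recycled by K2CO3-mediated racemisation.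

**Further compounds**
F1 | step 3 | 5,7-bis(benzyloxy)-2-[4-(benzyloxy)phenyl]-8-iodo-4H-chromen-4-one | Ic1c(OCc2ccccc2)cc(OCc2ccccc2)c2c(=O)cc(-c3ccc(OCc4ccccc4)cc3)oc12
F2 | step 3 | 5,7-bis(benzyloxy)-2-[4-(benzyloxy)phenyl]-8-(trimethylstannyl)-4H-chromen-4-one | C[Sn](C)(C)c1c(OCc2ccccc2)cc(OCc2ccccc2)c2c(=O)cc(-c3ccc(OCc4ccccc4)cc3)oc12
F3 | step 4 | (2S)-5-hydroxy-7-(methoxymethoxy)-2-[4-(methoxymethoxy)phenyl]chroman-4-one | O=C1C[C@@H](c2ccc(OCOC)cc2)Oc2cc(OCOC)cc(O)c21
F4 | step 4 | 5,7-bis(methoxymethoxy)-2-[4-(methoxymethoxy)phenyl]-4H-chromen-4-one | O=c1cc(-c2ccc(OCOC)cc2)oc2cc(OCOC)cc(OCOC)c12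
F5 | step 4 | {5,7-bis(methoxymethoxy)-2-[4-(methoxymethoxy)phenyl]-4-oxo-4H-chromen-8-yl}lead triacetate | CC(=O)O[Pb](OC(C)=O)(OC(C)=O)c1c(OCOC)cc(OCOC)c2c(=O)cc(-c3ccc(OCOC)cc3)oc12
F6 | step 4 | (2S)-6-{5,7-bis(methoxymethoxy)-2-[4-(methoxymethoxy)phenyl]-4-oxo-4H-chromen-8-yl}-5-hydroxy-7-(methoxymethoxy)-2-[4-(methoxymethoxy)phenyl]chroman-4-one | O=C1C[C@@H](c2ccc(OCOC)cc2)Oc2cc(OCOC)c(-c3c(OCOC)cc(OCOC)c4c(=O)cc(-c5ccc(OCOC)cc5)oc34)c(O)c21
F7 | step 1 | racemic 7-(benzyloxy)-2-[4-(benzyloxy)phenyl]-5-hydroxychroman-4-one | O=C1CC(c2ccc(OCc3ccccc3)cc2)Oc2cc(OCc3ccccc3)cc(O)c21
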